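**Plan**

- Numbering: ring C1–C6, with C1 the quaternary carbinol bearing C7H2OBz, C2–OH, C3H2, C4H2, C5–OBz, C6–OH. The C3–C4 edge is the only pair of neighbouring ring carbons free of heteroatoms, so retrosynthesis cuts it first and carries it as a C3=C4 alkene closed by olefin metathesis of a 1,7-diene.
- The open-chain diene is then cut at C1–C2 (a C7–C1(=O)–C6 ketone plus a γ-silyloxyallyl stannane). The ketone's C1/C7 unit is traced back to one vinyl group of a (3R,4R)-divinyl diol.
- Forward: diol → O5 monobenzoate → hydroxyl-directed epoxidation of the neighbouring vinyl → O6 benzyloxymethyl ether → benzoate opening at C7 → C1 ketone → chelation-controlled allylation (C1–C2, chain complete) → ring closure at C3=C4 (the only ring) → hydrogenation/hydrogenolysis → desilylation.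
- Stereochemistry: C5 and C6 come unchanged from the chiral-pool diol. C1 is set by Cram-chelate addition (MgBr2 on C1=O and the O6 ether) anti to the C5 arm. C2 is set in the same step by the syn-selective open transition state of the (Z)-stannane. Ring closure and end game touch no stereocentre.

Key step: step 8

Assumption: diol 1 is taken as a purchasable chiral-pool compound (otherwise three known steps from D-mannitol through the 1,6-dibromide and zinc elimination), and the locants C1–C7 defined above are used for all intermediates.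

Step 1
Reactants: 1 (3R,4R)-hexa-1,5-diene-3,4-diol; 2 benzoyl chloride
Product: 3 (3R,4R)-4-hydroxyhexa-1,5-dien-3-yl benzoate
Conditions: BzCl (1.05 equiv), Me2SnCl2 (5 mol %), K2CO3, THF, rt
Reagents that add atoms: benzoyl chloride, O=C(Cl)c1ccccc1
Why: Tin-catalysed monoacylation of a 1,2-diol stops after the first benzoylation, and since the two hydroxyls of this twofold-symmetric diol are homotopic a single monoester (the O5 benzoate) results with both stereocentres untouched.

Step 2
Reactants: 3 (3R,4R)-4-hydroxyhexa-1,5-dien-3-yl benzoate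
Product: 4 (1S,2R)-1-hydroxy-1-[(2R)-oxiran-2-yl]but-3-en-2-yl benzoate
Conditions: Ti(OiPr)4 (10 mol %), L-(+)-DIPT (12 mol %), t-BuOOH, 4 Å MS, CH2Cl2, −20 °C
Reagents that add atoms: tert-butyl hydroperoxide, CC(C)(C)OO
Why: Sharpless epoxidation acts only on the alkene of the free allylic alcohol (the allylic benzoate cannot bind titanium), which tells the two vinyl groups apart, and with L-(+)-tartrate, the ligand matched to this carbinol, the erythro epoxide is expected; the new centre is the future C1 and is erased in step 5.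

Step 3
Reactants: 4 (1S,2R)-1-hydroxy-1-[(2R)-oxiran-2-yl]but-3-en-2-yl benzoate
Product: 5 (1S,2R)-1-[(benzyloxy)methoxy]-1-[(2R)-oxiran-2-yl]but-3-en-2-yl benzoate
Conditions: BnOCH2Cl, i-Pr2NEt, CH2Cl2, 0 °C → rt
Reagents that add atoms: benzyl chloromethyl ether, ClCOCc1ccccc1
Why: Alkylation of the secondary alcohol with the chloromethyl ether under a hindered amine base (acetal-type ether formation) leaves epoxide and ester untouched and places on O6 a chelating group that hydrogenolysis removes later.

Step 4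
Reactants: 5 (1S,2R)-1-[(benzyloxy)methoxy]-1-[(2R)-oxiran-2-yl]but-3-en-2-yl benzoate; 6 benzoic acid
Product: 7 (2R,3R,4R)-4-(benzoyloxy)-3-[(benzyloxy)methoxy]-2-hydroxyhex-5-en-1-yl benzoate
Conditions: PhCO2H (1.5 equiv), Bu4NBr (10 mol %), MeCN, 70 °C
Reagents that add atoms: benzoic acid, O=C(O)c1ccccc1
Why: Halide-catalysed SN2 opening of the terminal epoxide by benzoate occurs at the unhindered C7 methylene, so the C7 benzoate forms while the C1–O bond is kept as a free secondary alcohol.

Step 5
Reactants: 7 (2R,3R,4R)-4-(benzoyloxy)-3-[(benzyloxy)methoxy]-2-hydroxyhex-5-en-1-yl benzoate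
Product: 8 (3S,4R)-4-(benzoyloxy)-3-[(benzyloxy)methoxy]-2-oxohex-5-en-1-yl benzoate
Conditions: Dess–Martin periodinane, CH2Cl2, 0 °C → rt
Reagents that add atoms: none
Why: Dess–Martin oxidation turns the only free alcohol into the C1 ketone under near-neutral conditions that should neither epimerise C6 nor eliminate the β-benzoate.

Step 6
Reactants: 9 allyloxy(tert-butyl)dimethylsilane
Product: 11 (Z)-tert-butyldimethyl{[3-(tributylstannyl)prop-1-en-1-yl]oxy}silane, via (Z)-3-silyloxyallyllithium 10 (not isolated)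
Conditions: s-BuLi, THF–HMPA, −78 °C; then Bu3SnCl, −78 °C → rt
Reagents that add atoms: tributyltin chloride, CCCC[Sn](Cl)(CCCC)CCCC
Why: Allylic deprotonation gives an oxygen-coordinated (Z)-oxyallyl anion that tributyltin chloride traps at the carbon remote from oxygen (metalation–stannylation), which fixes the (Z)-enol ether geometry.

Step 7
Reactants: 8 (3S,4R)-4-(benzoyloxy)-3-[(benzyloxy)methoxy]-2-oxohex-5-en-1-yl benzoate; 11 (Z)-tert-butyldimethyl{[3-(tributylstannyl)prop-1-en-1-yl]oxy}silane
Product: 12 (2R,3S,4R)-4-(benzoyloxy)-3-[(benzyloxy)methoxy]-2-[(1R)-1-{[tert-butyl(dimethyl)silyl]oxy}prop-2-en-1-yl]-2-hydroxyhex-5-en-1-yl benzoate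
Conditions: MgBr2·OEt2 (3 equiv), CH2Cl2, −20 °C → rt
Reagents that add atoms: stannane 11, CCCC[Sn](CCCC)(CCCC)C/C=C\O[Si](C)(C)C(C)(C)C
Why: In this Lewis-acid-promoted allylstannane addition (SE2′) the ketone is held as a five-membered magnesium chelate between C1=O and the O6 acetal oxygen, so the oxygen-bearing carbon of the stannane should enter from the face opposite the C5 arm (Cram chelate, sets C1), while the open transition state of the (Z)-stannane keeps its OTBS group away from the chelate ring and should give the 1,2-syn diol monoether (sets C2).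

Step 8
Reactants: 12 (2R,3S,4R)-4-(benzoyloxy)-3-[(benzyloxy)methoxy]-2-[(1R)-1-{[tert-butyl(dimethyl)silyl]oxy}prop-2-en-1-yl]-2-hydroxyhex-5-en-1-yl benzoate
Product: 13 [(1R,2R,5R,6S)-5-(benzoyloxy)-6-[(benzyloxy)methoxy]-2-{[tert-butyl(dimethyl)silyl]oxy}-1-hydroxycyclohex-3-en-1-yl]methyl benzoate
Conditions: RuCl2(=CHPh)(PCy3)(H2IMes) (second-generation Grubbs catalyst, 5 mol %), CH2Cl2 (0.005 M), 40 °C
Reagents that add atoms: none
Why: The ruthenium benzylidene exchanges with one of the two monosubstituted vinyl groups, the new alkylidene adds to the other vinyl group in an intramolecular [2+2] cycloaddition, and cycloreversion of the ruthenacyclobutane releases the C3=C4 alkene, with loss of ethylene driving the turnover (ring-closing olefin metathesis, the standard entry to conduritol-type polyoxygenated cyclohexenes). The single ring closes as a six-membered carbocycle by joining C3 to C4 of the 1,7-diene, and the ring size allows only the cis alkene. No stereocentre is formed or disturbed, because C1, C2, C5 and C6 stay sp3 and carry no acidic or metal-bound position. The selectivity needed is ring closure over intermolecular metathesis; it is secured by high dilution, by the fully substituted C1 and the oxygen substituents on C2, C5 and C6 that favour the folded rotamer, and by the reluctance of allylically oxygenated terminal alkenes to homodimerise. The free tertiary alcohol, the two benzoates, the acetal and the silyl ether are all tolerated by this catalyst.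

Step 9
Reactants: 13 [(1R,2R,5R,6S)-5-(benzoyloxy)-6-[(benzyloxy)methoxy]-2-{[tert-butyl(dimethyl)silyl]oxy}-1-hydroxycyclohex-3-en-1-yl]methyl benzoate
Product: 15 [(1R,2R,5R,6S)-5-(benzoyloxy)-2-{[tert-butyl(dimethyl)silyl]oxy}-1,6-dihydroxycyclohexyl]methyl benzoate, via saturated benzyloxymethyl ether 14 (not isolated)
Conditions: H2 (1 atm), Pd(OH)2/C, EtOAc–EtOH, rt
Reagents that add atoms: none
Why: Heterogeneous catalytic hydrogenation first saturates the cis C3=C4 alkene and then hydrogenolyses the benzyl C–O bond of the acetal, whose hemiacetal residue loses formaldehyde, while benzoates and silyl ether are inert and no stereocentre is involved.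

Step 10
Reactants: 15 [(1R,2R,5R,6S)-5-(benzoyloxy)-2-{[tert-butyl(dimethyl)silyl]oxy}-1,6-dihydroxycyclohexyl]methyl benzoate
Product: 16 [(1S,2R,5R,6S)-5-(benzoyloxy)-1,2,6-trihydroxycyclohexyl]methyl benzoate (CNP0264996.1)
Conditions: HF·pyridine, THF–pyridine, 0 °C → rt
Reagents that add atoms: none
Why: Fluoride cleaves the Si–O bond (desilylation) under buffered, mildly acidic conditions, so the last hydroxyl is freed without the base that would let the benzoates migrate.

**Compound list**

1 | (3R,4R)-hexa-1,5-diene-3,4-diol | C=C[C@@H](O)[C@H](O)C=C | starting material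
2 | benzoyl chloride | O=C(Cl)c1ccccc1 | starting material
3 | (3R,4R)-4-hydroxyhexa-1,5-dien-3-yl benzoate | C=C[C@@H](OC(=O)c1ccccc1)[C@H](O)C=C | intermediate
4 | (1S,2R)-1-hydroxy-1-[(2R)-oxiran-2-yl]but-3-en-2-yl benzoate | C=C[C@@H](OC(=O)c1ccccc1)[C@H](O)[C@H]2CO2 | intermediate
5 | (1S,2R)-1-[(benzyloxy)methoxy]-1-[(2R)-oxiran-2-yl]but-3-en-2-yl benzoate | C=C[C@@H](OC(=O)c1ccccc1)[C@H](OCOCc2ccccc2)[C@H]3CO3 | intermediate
6 | benzoic acid | O=C(O)c1ccccc1 | starting material
7 | (2R,3R,4R)-4-(benzoyloxy)-3-[(benzyloxy)methoxy]-2-hydroxyhex-5-en-1-yl benzoate | C=C[C@@H](OC(=O)c1ccccc1)[C@H](OCOCc2ccccc2)[C@H](O)COC(=O)c3ccccc3 | intermediate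
8 | (3S,4R)-4-(benzoyloxy)-3-[(benzyloxy)methoxy]-2-oxohex-5-en-1-yl benzoate | C=C[C@@H](OC(=O)c1ccccc1)[C@H](OCOCc2ccccc2)C(=O)COC(=O)c3ccccc3 | intermediate
9 | allyloxy(tert-butyl)dimethylsilane | C=CCO[Si](C)(C)C(C)(C)C | starting material
10 | (Z)-[3-(tert-butyldimethylsilyloxy)prop-2-en-1-yl]lithium | [Li]C/C=C\O[Si](C)(C)C(C)(C)C | intermediate
11 | (Z)-tert-butyldimethyl{[3-(tributylstannyl)prop-1-en-1-yl]oxy}silane | CCCC[Sn](CCCC)(CCCC)C/C=C\O[Si](C)(C)C(C)(C)C | intermediate
12 | (2R,3S,4R)-4-(benzoyloxy)-3-[(benzyloxy)methoxy]-2-[(1R)-1-{[tert-butyl(dimethyl)silyl]oxy}prop-2-en-1-yl]-2-hydroxyhex-5-en-1-yl benzoate | O=C(OC[C@](O)([C@H](O[Si](C)(C)C(C)(C)C)C=C)[C@@H](OCOCc1ccccc1)[C@H](OC(=O)c2ccccc2)C=C)c3ccccc3 | intermediate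
13 | [(1R,2R,5R,6S)-5-(benzoyloxy)-6-[(benzyloxy)methoxy]-2-{[tert-butyl(dimethyl)silyl]oxy}-1-hydroxycyclohex-3-en-1-yl]methyl benzoate | O=C(OC[C@]1(O)[C@H](O[Si](C)(C)C(C)(C)C)C=C[C@@H](OC(=O)c2ccccc2)[C@@H]1OCOCc3ccccc3)c4ccccc4 | intermediate
14 | [(1R,2R,5R,6S)-5-(benzoyloxy)-6-[(benzyloxy)methoxy]-2-{[tert-butyl(dimethyl)silyl]oxy}-1-hydroxycyclohexyl]methyl benzoate | O=C(OC[C@]1(O)[C@H](O[Si](C)(C)C(C)(C)C)CC[C@@H](OC(=O)c2ccccc2)[C@@H]1OCOCc3ccccc3)c4ccccc4 | intermediate
15 | [(1R,2R,5R,6S)-5-(benzoyloxy)-2-{[tert-butyl(dimethyl)silyl]oxy}-1,6-dihydroxycyclohexyl]methyl benzoate | O=C(OC[C@]1(O)[C@H](O[Si](C)(C)C(C)(C)C)CC[C@@H](OC(=O)c2ccccc2)[C@@H]1O)c3ccccc3 | intermediate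
16 | [(1S,2R,5R,6S)-5-(benzoyloxy)-1,2,6-trihydroxycyclohexyl]methyl benzoate | O=C(OC[C@]1(O)[C@H](O)CC[C@@H](OC(=O)c2ccccc2)[C@@H]1O)c1ccccc1 | target

**Step count and risks**

Total step count: 10. Longest linear sequence: 9 steps (1 → 16 by steps 1–5 and 7–10); step 6 is a one-step side branch.

Steps most likely to fail:

1. Step 7. The addition may stall on the hindered, doubly α-oxygenated ketone. The open transition state may also lose its syn preference, because C7H2OBz sits where an aldehyde hydrogen would be, so that the C2 epimer forms. The fallback builds C2 at the aldehyde oxidation level, where chelation-controlled addition of this stannane is an established route to the syn,syn pattern, and brings in C7 last. It sets out from 5. Periodic acid (H5IO6, THF–Et2O, 0 °C) cleaves the terminal epoxide to the aldehyde (3R,4S)-4-[(benzyloxy)methoxy]-5-oxopent-1-en-3-yl benzoate F1. MgBr2·OEt2 with stannane 11 should then give the syn,syn alcohol (3R,4R,5R,6R)-4-[(benzyloxy)methoxy]-6-{[tert-butyl(dimethyl)silyl]oxy}-5-hydroxyocta-1,7-dien-3-yl benzoate F2. Dess–Martin oxidation gives the ketone (3R,4S,6R)-4-[(benzyloxy)methoxy]-6-{[tert-butyl(dimethyl)silyl]oxy}-5-oxoocta-1,7-dien-3-yl benzoate F3. Corey–Chaykovsky methylenation (Me3S+ I−, KN(SiMe3)2, THF, −20 °C) should add anti to both α-oxygen substituents (Felkin–Anh, the two α-centres reinforcing each other) and give the spiro-epoxide (1S,2R)-1-[(benzyloxy)methoxy]-1-{(2R)-2-[(1R)-1-{[tert-butyl(dimethyl)silyl]oxy}prop-2-en-1-yl]oxiran-2-yl}but-3-en-2-yl benzoate F4. Benzoic acid with Bu4NBr, as in step 4, opens F4 at its CH2 carbon and the route is rejoined at 12.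

2. Step 9. Palladium may hydrogenolyse the allylic C5–O benzoate or the allylic C2–O silyl ether, or move the double bond, before the alkene is saturated. The fallback separates the two events and sets out from 13. Diimide (from 2-nitrobenzenesulfonyl hydrazide and Et3N, CH2Cl2, rt) reduces C3=C4 without any C–O cleavage and gives 14, which is isolated this time. Pd(OH)2/C and H2 then only have to remove the benzyloxymethyl ether, and the route is rejoined at 15.

3. Step 4. Under the warm carboxylate conditions the new benzoate may migrate from O7 to the neighbouring O1, or the opening may be slow, so that the wrong hydroxyl is offered to the oxidant. The fallback changes the order of oxidation and acylation and sets out from 5. MgBr2·OEt2 (Et2O, 0 °C) opens the epoxide at C7 to the bromohydrin (3R,4R,5S)-4-[(benzyloxy)methoxy]-6-bromo-5-hydroxyhex-1-en-3-yl benzoate F5. Dess–Martin oxidation gives the α-bromoketone (3R,4S)-4-[(benzyloxy)methoxy]-6-bromo-5-oxohex-1-en-3-yl benzoate F6. PhCO2Na in DMF at rt displaces bromide (SN2 at an α-halo ketone), where no free hydroxyl is left for the ester to migrate to, and the route is rejoined at 8.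

Further compounds
F1 | step 7 | (3R,4S)-4-[(benzyloxy)methoxy]-5-oxopent-1-en-3-yl benzoate | O=C[C@@H](OCOCc1ccccc1)[C@H](OC(=O)c2ccccc2)C=C
F2 | step 7 | (3R,4R,5R,6R)-4-[(benzyloxy)methoxy]-6-{[tert-butyl(dimethyl)silyl]oxy}-5-hydroxyocta-1,7-dien-3-yl benzoate | C=C[C@@H](O[Si](C)(C)C(C)(C)C)[C@H](O)[C@@H](OCOCc1ccccc1)[C@H](OC(=O)c2ccccc2)C=C
F3 | step 7 | (3R,4S,6R)-4-[(benzyloxy)methoxy]-6-{[tert-butyl(dimethyl)silyl]oxy}-5-oxoocta-1,7-dien-3-yl benzoate | C=C[C@@H](O[Si](C)(C)C(C)(C)C)C(=O)[C@@H](OCOCc1ccccc1)[C@H](OC(=O)c2ccccc2)C=C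
F4 | step 7 | (1S,2R)-1-[(benzyloxy)methoxy]-1-{(2R)-2-[(1R)-1-{[tert-butyl(dimethyl)silyl]oxy}prop-2-en-1-yl]oxiran-2-yl}but-3-en-2-yl benzoate | C=C[C@@H](O[Si](C)(C)C(C)(C)C)[C@@]1(CO1)[C@@H](OCOCc2ccccc2)[C@H](OC(=O)c3ccccc3)C=C
F0 | step 9 | none | none
F5 | step 4 | (3R,4R,5S)-4-[(benzyloxy)methoxy]-6-bromo-5-hydroxyhex-1-en-3-yl benzoate | C=C[C@@H](OC(=O)c1ccccc1)[C@H](OCOCc2ccccc2)[C@H](O)CBr
F6 | step 4 | (3R,4S)-4-[(benzyloxy)methoxy]-6-bromo-5-oxohex-1-en-3-yl benzoate | C=C[C@@H](OC(=O)c1ccccc1)[C@H](OCOCc2ccccc2)C(=O)CBr
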